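The constants belong to no real substance.

Start from the amounts: east holds the same free monomer as south-west and about half of its initiator.

| flask | free monomer | initiator | time |
|---|---|---|---|
| south-west | 0.50 M | 3.1 mM | 20 h |
| east | 0.50 M | 1.5 mM | 20 h |

    initiator → 2 initiating radical (k1 = 0.0049 s⁻¹)
    free monomer + initiating radical → growing radical + monomer in chains (k2 = 2.5 × 10⁵ M⁻¹ s⁻¹)
    free monomer + growing radical → monomer in chains + growing radical, rate k3*[growing radical]*[free monomer] (k3 = 7800 M⁻¹ s⁻¹)
    monomer in chains → over-reaction product (k4 = 3.4 × 10⁻⁶ s⁻¹)
    2 growing radical → dead chain (k5 = 3 × 10⁸ M⁻¹ s⁻¹)

* which of the two ends with the longer chains by the average number of monomer units in a chain (living and dead chains, two that joined counted as one) ("neither" if they lie within 10%) (south-west / east / neither)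
* average number of monomer units in a chain (living and dead chains, two that joined counted as one) at the end, south-west
* average number of monomer units in a chain (living and dead chains, two that joined counted as one) at the end, east

- for a step with 2 of a species take k times the square, and two of it per event
- the average divides the monomer in chains by the number of chains, living and dead together; two radicals that join make one chain
- run time (south-west): 20 h

Here is my own reckoning. Count lifetimes first. The initiator has a half-life of 2.4 min, so the run lasts 509 half-lives, and in both flasks its radicals come in the first minutes. One initiator gives two radicals and two radicals make one chain, so take c(chains) = c(initiator charged).

While radicals form as fast as they pair off, c(growing radical) = √(splitting constant × c(initiator) / joining constant). Summing growth over the decay of the initiator gives the natural log of how far free monomer falls: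

reach = 2 × growth constant × √(c(initiator charged) / (splitting constant × joining constant))

south-west: 0.716, so 51.1% of the free monomer is used

east: 0.498, so 39.2% is used

By this reckoning growth stops with free monomer left (dead-end polymerisation). The chains then sit for the run and lose monomer in chains over 0.245 lifetimes of the over-reaction step. Call the share of monomer in chains still there after the run the kept share, e to the minus those lifetimes: 0.783.

length = c(free monomer charged) × used share × kept share / c(initiator charged)

south-west: 64.6; east: 102

From south-west to east the initiator charge drops by a factor 2.07 and the used share by 1.30, so east comes out longer, well past the margin of 10%.

The forecast says east, with 65.5 for south-west and 103 for east, since “the radicals then pair off to leave about one chain per initiator molecule”. My lengths stand slightly lower.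

The simulation gives east, with 65.7 for south-west and 104 for east.

In east, half of the growth up to the end of the run is done by 0.0654 h and half of the over-reaction up to the end of the run by 9.45 h. South-west at the end holds 40.7% monomer in chains and 11.2% over-reaction product, both in percent of the free monomer charged, a kept share of 0.784 against the reckoned 0.783.

Now take the neighbour of east charged with 0.0060 M of initiator. Over the same time the kept share is still 0.783, and the reach of 0.997 gives a length of 41.2. The simulation of that flask gives 42.0.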